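**Retrosynthetic overview**

- The strategy rests on the pyridone ring, which carries N1, C2–CH2OH, C3–OMe and C4=O in a row and is fused through C4a/C8a to the cyclohexane ring that holds C5. This is a maltol-type array, so N1–OMe is taken back to a pyranone ring oxygen (exchange with methoxyamine, last step) and C3–OMe to C3–OH.
- The 3-hydroxy-4-pyranone is disconnected to a 2-furyl carbinol by halogen oxidation and rearrangement: furan C2 becomes C3, the furan C3–H becomes C4=O, the carbinol carbon becomes C2, and the carbinol oxygen becomes O1 bonded to C8a.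
- The carbinol comes from C2-lithiation of (4R)-4-octyl-4,5,6,7-tetrahydro-1-benzofuran and addition to (benzyloxy)acetaldehyde. The furan comes from Paal–Knorr closure of a 1,4-keto aldehyde made by ozonolysis of trans-2-allyl-3-octylcyclohexanone.
- The C5 stereocentre comes from a copper-catalysed asymmetric conjugate addition of dioctylzinc to cyclohex-2-en-1-one, with palladium-catalysed allylation of the zinc enolate in the same flask.
- Ring order: carbocycle (bought), furan (step 4), 4-pyranone at the expense of the furan (step 6), pyridone by O-to-N exchange (step 9).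

Key step: step 6

Assumption: centres that are erased later (C2 of 6, C1 of 7, the carbinol carbon of 11, C2 and C8a of 12 and 13) are carried as epimer mixtures; 6 and 7 are drawn as the expected trans isomers, and the sense of induction in step 2 is taken from the ethyl analogue and should be confirmed on 6.

**Step 1**
Reactants: 1 1-iodooctane
Product: 2 dioctylzinc
Conditions: Et2Zn (neat, excess), CuI (cat.), 50 °C; then EtI and excess Et2Zn removed at 50 °C under high vacuum; taken up in toluene
Reagents that add atoms: diethylzinc, CC[Zn]CC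
Why: The CuI-catalysed iodine–zinc exchange of a primary alkyl iodide with Et2Zn, driven by removal of volatile iodoethane, should give the salt-free dialkylzinc that the copper-catalysed addition needs.

**Step 2**
Reactants: 2 dioctylzinc, 3 cyclohex-2-en-1-one, 4 allyl acetate
Product: 6 (2S,3R)-3-octyl-2-(prop-2-en-1-yl)cyclohexan-1-one, via octylzinc enolate 5 (not isolated)
Conditions: Cu(OTf)2 (2 mol%), (R,S,S)-phosphoramidite [from (R)-BINOL and bis((S)-1-phenylethyl)amine] (4 mol%), toluene, –30 °C; then Pd(PPh3)4 (4 mol%), allyl acetate, 0 °C to rt; aq NH4Cl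
Reagents that add atoms: none
Why: The copper-phosphoramidite asymmetric conjugate addition of a dialkylzinc to cyclohexenone should set C3 as R, since the ligand is the mirror image of the one that gives (S)-3-alkylcyclohexanones, and the regiodefined zinc enolate should then be allylated at C2 trans to the octyl group in a Tsuji–Trost allylation (this C2 centre is erased in step 4).

**Step 3**
Reactants: 6 (2S,3R)-3-octyl-2-(prop-2-en-1-yl)cyclohexan-1-one
Product: 7 2-[(1S,2R)-2-octyl-6-oxocyclohexyl]acetaldehyde
Conditions: O3, CH2Cl2, –78 °C; then Me2S, –78 °C to rt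
Reagents that add atoms: ozone, [O-][O+]=O
Why: Ozonolysis with reductive work-up should cleave the terminal alkene, the only oxidisable group, to the 1,4-keto aldehyde.

**Step 4**
Reactants: 7 2-[(1S,2R)-2-octyl-6-oxocyclohexyl]acetaldehyde
Product: 8 (4R)-4-octyl-4,5,6,7-tetrahydro-1-benzofuran
Conditions: TsOH·H2O (5 mol%), toluene, 4 Å molecular sieves, 80 °C
Reagents that add atoms: none
Why: Acid-catalysed Paal–Knorr cyclodehydration of the 1,4-keto aldehyde should give the furan; the octyl-bearing carbon is beta to the ketone, is not enolisable, and keeps its configuration.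

**Step 5**
Reactants: 8 (4R)-4-octyl-4,5,6,7-tetrahydro-1-benzofuran, 9 (benzyloxy)acetaldehyde
Product: 11 2-(benzyloxy)-1-[(4R)-4-octyl-4,5,6,7-tetrahydro-1-benzofuran-2-yl]ethan-1-ol (both carbinol epimers), via 2-lithiofuran 10 (not isolated)
Conditions: n-BuLi, THF, –78 to 0 °C; then 9, –78 °C; aq NH4Cl
Reagents that add atoms: none
Why: Alpha-lithiation of the furan at C2, its only free alpha position, followed by 1,2-addition to the aldehyde at low temperature should give the furyl carbinol; the new carbinol centre is not controlled and need not be, since it becomes the sp2 C2 of the pyranone.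

**Step 6**
Reactants: 11 2-(benzyloxy)-1-[(4R)-4-octyl-4,5,6,7-tetrahydro-1-benzofuran-2-yl]ethan-1-ol
Product: 14 (5R)-2-[(benzyloxy)methyl]-3-hydroxy-5-octyl-5,6,7,8-tetrahydro-4H-chromen-4-one, via hemiketal enone 12 (not isolated), via bromo enone 13 (not isolated)
Conditions: NBS (1.05 equiv), MeCN/H2O 3:1, 0 °C, dark; NBS (1.05 equiv), 0 to 20 °C; then 1 M H2SO4, 80 °C
Reagents that add atoms: water, O
Why: NBS brominates the electron-rich furan at its alpha carbons, water captures the cation and the 2,5-dihydroxy-2,5-dihydrofuran opens to the Z-enedione, whose secondary carbinol oxygen adds to the C8a ketone in a 6-exo-trig hemiketalisation to give 12 (Achmatowicz rearrangement; this closes the pyran ring and forms the O1–C8a bond). The HBr set free turns the second equivalent of NBS into Br2, which adds to C4=C4a, and elimination through the C3 enol leaves bromine on C4 (13); on heating in acid C2–H enolises, the tertiary C8a–OH ionises to a 3-hydroxy-4-bromopyrylium ion and water displaces bromide at C4, which forms the C4=O bond and the aromatic 3-hydroxy-4-pyranone. The closest known reaction type is the two-equivalent halogen conversion of 1-(2-furyl)alkanols into maltol and ethyl maltol, of which this is the 5,6-annulated case. No lasting stereocentre is created: C2 and C8a of 12 and 13 become sp2, and the furan C3–H, the only unsubstituted ring position, is the carbon that becomes C4. Closure must occur through the secondary oxygen only, which the benzyl ether on the primary oxygen secures (a free diol would be trapped as a bicyclic ketal), and C5, whose hydrogen is gamma to the C3 ketone in 12 and 13, must keep its configuration. Gamma-enolisation would need a C4a=C5 double bond that forces the octyl group into the plane against the C4 substituent (allylic 1,3-strain, severe once C4 carries bromine), and cold oxidation followed by prompt aromatisation keeps these enones short-lived; in 14 the C5 hydrogen is no longer enolisable.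

**Step 7**
Reactants: 14 (5R)-2-[(benzyloxy)methyl]-3-hydroxy-5-octyl-5,6,7,8-tetrahydro-4H-chromen-4-one
Product: 15 (5R)-3-hydroxy-2-(hydroxymethyl)-5-octyl-5,6,7,8-tetrahydro-4H-chromen-4-one
Conditions: BCl3 (3 equiv), CH2Cl2, –78 to 0 °C; MeOH quench, aqueous work-up
Reagents that add atoms: none
Why: Lewis-acid cleavage of the benzyl ether by BCl3 (chloride attacks the benzylic carbon) should free the primary alcohol; the C3–OH/C4=O pair is only held as a boron chelate that methanolysis releases, and the fully substituted pyranone ring offers no site for Friedel–Crafts benzylation.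

**Step 8**
Reactants: 15 (5R)-3-hydroxy-2-(hydroxymethyl)-5-octyl-5,6,7,8-tetrahydro-4H-chromen-4-one
Product: 16 (5R)-2-(hydroxymethyl)-3-methoxy-5-octyl-5,6,7,8-tetrahydro-4H-chromen-4-one
Conditions: MeI (1.2 equiv), K2CO3, acetone, 40 °C
Reagents that add atoms: iodomethane, CI
Why: In this Williamson etherification K2CO3 deprotonates only the acidic enolic C3–OH (as in the selective O-methylation of kojic acid), so the primary alcohol should stay free.

**Step 9**
Reactants: 16 (5R)-2-(hydroxymethyl)-3-methoxy-5-octyl-5,6,7,8-tetrahydro-4H-chromen-4-one, 17 O-methylhydroxylamine hydrochloride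
Product: 18 (5R)-2-(hydroxymethyl)-1,3-dimethoxy-5-octyl-5,6,7,8-tetrahydroquinolin-4(1H)-one
Conditions: MeONH2·HCl (5 equiv), NaOAc, EtOH/H2O 1:1, 80 °C, sealed tube
Reagents that add atoms: none
Why: In this pyranone-to-pyridone exchange the nitrogen of methoxyamine adds in conjugate fashion at C2 or C8a, the ring opens and recloses on nitrogen with loss of water; the O-methyl group blocks closure through oxygen, and C5 is not enolisable in the open intermediate.

**Compound list**

1 | 1-iodooctane | CCCCCCCCI | starting material
2 | dioctylzinc | CCCCCCCC[Zn]CCCCCCCC | intermediate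
3 | cyclohex-2-en-1-one | O=C1C=CCCC1 | starting material
4 | allyl acetate | CC(=O)OCC=C | starting material
5 | octyl[(3R)-3-octylcyclohex-1-en-1-olato]zinc | CCCCCCCC[C@@H]1CCCC(O[Zn]CCCCCCCC)=C1 | intermediate
6 | (2S,3R)-3-octyl-2-(prop-2-en-1-yl)cyclohexan-1-one | CCCCCCCC[C@@H]1CCCC(=O)[C@H]1CC=C | intermediate
7 | 2-[(1S,2R)-2-octyl-6-oxocyclohexyl]acetaldehyde | CCCCCCCC[C@@H]1CCCC(=O)[C@H]1CC=O | intermediate
8 | (4R)-4-octyl-4,5,6,7-tetrahydro-1-benzofuran | CCCCCCCC[C@@H]1CCCc2occc12 | intermediate
9 | (benzyloxy)acetaldehyde | O=CCOCc1ccccc1 | starting material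
10 | [(4R)-4-octyl-4,5,6,7-tetrahydro-1-benzofuran-2-yl]lithium | CCCCCCCC[C@@H]1CCCc2oc([Li])cc12 | intermediate
11 | 2-(benzyloxy)-1-[(4R)-4-octyl-4,5,6,7-tetrahydro-1-benzofuran-2-yl]ethan-1-ol | CCCCCCCC[C@@H]1CCCc2oc(C(O)COCc3ccccc3)cc12 | intermediate
12 | (5R)-2-[(benzyloxy)methyl]-8a-hydroxy-5-octyl-5,6,7,8-tetrahydro-2H-chromen-3(8aH)-one | CCCCCCCC[C@@H]1CCCC2(O)OC(COCc3ccccc3)C(=O)C=C12 | intermediate
13 | (5R)-2-[(benzyloxy)methyl]-4-bromo-8a-hydroxy-5-octyl-5,6,7,8-tetrahydro-2H-chromen-3(8aH)-one | CCCCCCCC[C@@H]1CCCC2(O)OC(COCc3ccccc3)C(=O)C(Br)=C12 | intermediate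
14 | (5R)-2-[(benzyloxy)methyl]-3-hydroxy-5-octyl-5,6,7,8-tetrahydro-4H-chromen-4-one | CCCCCCCC[C@@H]1CCCc2oc(COCc3ccccc3)c(O)c(=O)c12 | intermediate
15 | (5R)-3-hydroxy-2-(hydroxymethyl)-5-octyl-5,6,7,8-tetrahydro-4H-chromen-4-one | CCCCCCCC[C@@H]1CCCc2oc(CO)c(O)c(=O)c12 | intermediate
16 | (5R)-2-(hydroxymethyl)-3-methoxy-5-octyl-5,6,7,8-tetrahydro-4H-chromen-4-one | CCCCCCCC[C@@H]1CCCc2oc(CO)c(OC)c(=O)c12 | intermediate
17 | O-methylhydroxylamine hydrochloride | CON.Cl | starting material
18 | (5R)-2-(hydroxymethyl)-1,3-dimethoxy-5-octyl-5,6,7,8-tetrahydroquinolin-4(1H)-one | CCCCCCCC[C@@H]1CCCc2c1c(=O)c(OC)c(CO)n2OC | target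

**Step count**

Total steps: 9. Longest linear sequence: 9 steps (1 to 18).

**Steps most likely to fail**

1. Step 6. The C5 configuration may erode through gamma-enolisation of the transient enones, or through proton loss from C5 when bromine adds to C4=C4a. The second bromination may also go to C2 instead of C4, and hot acid may start to cleave the benzyl ether before aromatisation is complete. The fallback sets out from 11 and comes back at 14. The oxidation is stopped after the first stage (NBS, 1.0 equiv, NaHCO3, THF/H2O, 0 °C) and hemiketal enone 12 is isolated. It is converted with MeOH, HC(OMe)3 and catalytic PPTS into the methyl ketal (5R)-2-[(benzyloxy)methyl]-8a-methoxy-5-octyl-5,6,7,8-tetrahydro-2H-chromen-3(8aH)-one F1. Nucleophilic epoxidation of the enone (tBuOOH, DBU, CH2Cl2, 0 °C) should give the epoxy ketone (5R)-2-[(benzyloxy)methyl]-4,4a-epoxy-8a-methoxy-5-octylhexahydro-2H-chromen-3(4H)-one F2. Acid (TFA in CH2Cl2, then warm dilute H2SO4) should open the epoxide at the tertiary C4a, shift hydride from C4 to give the 3,4-dione, eliminate methanol from C8a and enolise to 14. This is the known epoxy-ketone variant of the maltol synthesis and places the C4 oxygen without a halogen.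

2. Step 9. Conjugate addition of the weakly basic methoxyamine may be slow at C2 and C8a, which are both fully substituted, and condensation at C4 to an oxime ether may compete. The fallback sets out from 16 and comes back at 18. Hydroxylamine (NH2OH·HCl, NaOAc, EtOH/H2O, 80 °C), which is smaller and more nucleophilic, should give (5R)-1-hydroxy-2-(hydroxymethyl)-3-methoxy-5-octyl-5,6,7,8-tetrahydroquinolin-4(1H)-one F3. The acidic N–OH is then methylated selectively (MeI, K2CO3, DMF, rt) in the presence of the primary alcohol, so that the N–O–CH3 bond is made last by alkylation.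

3. Step 2. Enantiofacial control may be incomplete, ethyl may transfer from residual ethylzinc species, or the enolate may be allylated incompletely or twice. The fallback sets out from 1 and comes back at 8, replacing steps 1 to 4. Compound 1 and Mg in Et2O give octylmagnesium iodide F4, which is added to commercial 6,7-dihydro-1-benzofuran-4(5H)-one F5 to give 4-octyl-4,5,6,7-tetrahydro-1-benzofuran-4-ol F6. Dehydration with catalytic TsOH in toluene gives 4-octyl-6,7-dihydro-1-benzofuran F7. Asymmetric hydrogenation of the trisubstituted alkene with [Ir(cod)(tBu-PHOX)]BArF (H2, CH2Cl2, rt), using the ligand antipode that gives the 4R product, leads to 8.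

**Further compounds**

F1 | step 6 | (5R)-2-[(benzyloxy)methyl]-8a-methoxy-5-octyl-5,6,7,8-tetrahydro-2H-chromen-3(8aH)-one | CCCCCCCC[C@@H]1CCCC2(OC)OC(COCc3ccccc3)C(=O)C=C12
F2 | step 6 | (5R)-2-[(benzyloxy)methyl]-4,4a-epoxy-8a-methoxy-5-octylhexahydro-2H-chromen-3(4H)-one | CCCCCCCC[C@@H]1CCCC2(OC)OC(COCc3ccccc3)C(=O)C3OC123
F3 | step 9 | (5R)-1-hydroxy-2-(hydroxymethyl)-3-methoxy-5-octyl-5,6,7,8-tetrahydroquinolin-4(1H)-one | CCCCCCCC[C@@H]1CCCc2c1c(=O)c(OC)c(CO)n2O
F4 | step 2 | octylmagnesium iodide | CCCCCCCC[Mg]I
F5 | step 2 | 6,7-dihydro-1-benzofuran-4(5H)-one | O=C1CCCc2occc12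
F6 | step 2 | 4-octyl-4,5,6,7-tetrahydro-1-benzofuran-4-ol | CCCCCCCCC1(O)CCCc2occc12
F7 | step 2 | 4-octyl-6,7-dihydro-1-benzofuran | CCCCCCCCC1=CCCc2occc12
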